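**Retrosynthetic overview**
- Target ⇒ oleic acid + the monocyclic C20 allylic alcohol (ester C–O bond, made last).
- The alcohol ⇒ its C5 phenyl sulfone C1 acetate; the sulfone is removed by palladium/hydride and the acetate is cleaved in the same flask.
- The only ring (the 2,6,6-trimethylcyclohex-2-enyl unit) is formed late, on the complete open-chain C20 skeleton, by an enantioselective proton-initiated cation–olefin cyclisation of a geranylgeranyl-type tetraene. The C5 sulfone and the C1 acetate deactivate the two distal olefins, so the cascade should stop after one ring.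
- The open-chain C20 sulfone ⇒ lithiated (2E,6E)-farnesyl phenyl sulfone (C15) + (2E)-4-bromo-3-methylbut-2-enyl acetate (C5).
- The fragments come from (2E,6E)-farnesol and prenyl acetate.

Assumption: the ring stereocentre of the given SMILES is (S) by CIP analysis, and the (R)-configured acid of step 5 is taken to give the same sense of induction (natural 5S-type first ring) as in its known polyprenoid cyclisations; if the sense found is opposite, the mirror-image acid is used.

**Step 1**
Reactants: 1 (2E,6E)-farnesol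
Product: 3 (2E,6E)-farnesyl phenyl sulfone, via farnesyl bromide 2 (not isolated)
Conditions: PBr3 (0.4 equiv), Et2O, −10 °C; then PhSO2Na (1.5 equiv), DMF, rt
Reagents that add atoms: sodium benzenesulfinate (PhSO2Na), [Na+].[O-]S(=O)c1ccccc1
Why: SN2 bromination of the primary allylic alcohol and S-alkylation of the sulfinate (sulfone synthesis) are both direct displacements at C1, so the 2E,6E geometry is untouched.

**Step 2**
Reactants: 4 prenyl acetate (3-methylbut-2-en-1-yl acetate)
Product: 5 (2E)-4-hydroxy-3-methylbut-2-en-1-yl acetate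
Conditions: SeO2 (0.3 equiv), t-BuOOH (2.5 equiv), salicylic acid (0.1 equiv), CH2Cl2, rt
Reagents that add atoms: tert-butyl hydroperoxide, CC(C)(C)OO (terminal oxygen source, relayed through catalytic SeO2, O=[Se]=O)
Why: Catalytic SeO2/t-BuOOH allylic oxidation (ene reaction, then [2,3]-sigmatropic shift) attacks the E-methyl group of the gem-dimethyl olefin selectively, which fixes the E geometry of the new allylic alcohol.

**Step 3**
Reactants: 5 (2E)-4-hydroxy-3-methylbut-2-en-1-yl acetate
Product: 6 (2E)-4-bromo-3-methylbut-2-en-1-yl acetate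
Conditions: CBr4, PPh3, CH2Cl2, 0 °C
Reagents that add atoms: carbon tetrabromide, BrC(Br)(Br)Br
Why: Appel reaction, a neutral SN2 displacement at the primary allylic carbon that causes no allylic shift and leaves the acetate alone.

**Step 4**
Reactants: 3 (2E,6E)-farnesyl phenyl sulfone; 6 (2E)-4-bromo-3-methylbut-2-en-1-yl acetate
Product: 8 (2E,6E,10E)-3,7,11,15-tetramethyl-5-(phenylsulfonyl)hexadeca-2,6,10,14-tetraen-1-yl acetate (racemic at C5), via lithiated farnesyl phenyl sulfone 7 (not isolated)
Conditions: n-BuLi (0.98 equiv), THF, −78 °C; then 6, −78 → −40 °C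
Reagents that add atoms: none
Why: Alkylation of an α-sulfonyl allyl carbanion (Julia/Biellmann head-to-tail prenyl coupling) occurs at the carbon α to sulfur, and at −78 °C the SN2 reaction with the allylic bromide outruns attack on the acetate; the new C5 centre is racemic and is erased in step 6.

**Step 5**
Reactants: 8 (2E,6E,10E)-3,7,11,15-tetramethyl-5-(phenylsulfonyl)hexadeca-2,6,10,14-tetraen-1-yl acetate
Product: 9 (2E,6E)-3,7-dimethyl-5-(phenylsulfonyl)-9-[(1S)-2,6,6-trimethylcyclohex-2-en-1-yl]nona-2,6-dien-1-yl acetate (both C5 epimers, ring carbon S)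
Conditions: (R)-2-(2-fluorobenzyloxy)-2′-hydroxy-1,1′-binaphthyl (2.2 equiv), SnCl4 (2.0 equiv), toluene, −78 °C, 48 h; pyridine, then aq. NaHCO3
Reagents that add atoms: none
Why: Proposed new method: the chiral proton donor (a Lewis acid-assisted Brønsted acid, the binaphthol ether–SnCl4 complex) protonates the terminal isopropylidene in concert with attack of the C10=C11 π-bond on C15 through one enantiomeric chair fold, which sets (S) at the ring carbon, and the C11 tertiary cation then loses a C12 proton to the ring olefin instead of cyclising on, because C6=C7 (allylic sulfone next to the branched C5) and C2=C3 (allylic acetate) are inductively deactivated and hindered; the closest known reaction type is the enantioselective proton-initiated polyene cyclisation of homofarnesol, homofarnesic acid and homo(polyprenyl)arenes with the same acid, in which monocyclic olefins already appear as by-products from undeactivated polyenes.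

**Step 6**
Reactants: 9 (2E,6E)-3,7-dimethyl-5-(phenylsulfonyl)-9-[(1S)-2,6,6-trimethylcyclohex-2-en-1-yl]nona-2,6-dien-1-yl acetate
Product: 11 (2E,6E)-3,7-dimethyl-9-[(1S)-2,6,6-trimethylcyclohex-2-en-1-yl]nona-2,6-dien-1-ol, via lithium alkoxide of the hydroxy sulfone 10 (not isolated)
Conditions: LiBHEt3 (2.2 equiv), THF, −78 → 0 °C; then PdCl2(dppp) (5 mol%), LiBHEt3 (2 equiv), 0 °C; aq. NH4Cl
Reagents that add atoms: none
Why: LiBHEt3 first cleaves the acetate to the alkoxide, then zerovalent palladium (formed in situ from PdCl2(dppp), dppp = 1,3-bis(diphenylphosphino)propane) ionises the allylic C–S bond and hydride goes to the less substituted allyl terminus C5 (palladium-catalysed reductive desulfonylation of an allylic sulfone), so the E C6=C7 olefin stays in place and both C5 epimers converge to one enantiomer.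

**Step 7**
Reactants: 11 (2E,6E)-3,7-dimethyl-9-[(1S)-2,6,6-trimethylcyclohex-2-en-1-yl]nona-2,6-dien-1-ol; 12 oleic acid
Product: 13 (2E,6E)-3,7-dimethyl-9-[(1S)-2,6,6-trimethylcyclohex-2-en-1-yl]nona-2,6-dien-1-yl (9Z)-octadec-9-enoate (CNP0391302.1)
Conditions: DCC (1.2 equiv), DMAP (0.1 equiv), CH2Cl2, 0 °C → rt
Reagents that add atoms: none
Why: Steglich esterification (carbodiimide activation, DMAP acyl transfer) acylates the primary allylic alcohol under neutral conditions that leave the Z olefin of the oleate, the E olefins and the ring stereocentre untouched.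

**Compound list**
1 | (2E,6E)-farnesol, (2E,6E)-3,7,11-trimethyldodeca-2,6,10-trien-1-ol | OC/C=C(\C)CC/C=C(\C)CCC=C(C)C | starting material
2 | (2E,6E)-farnesyl bromide, (2E,6E)-1-bromo-3,7,11-trimethyldodeca-2,6,10-triene | BrC/C=C(\C)CC/C=C(\C)CCC=C(C)C | intermediate (not isolated)
3 | (2E,6E)-farnesyl phenyl sulfone, {[(2E,6E)-3,7,11-trimethyldodeca-2,6,10-trien-1-yl]sulfonyl}benzene | O=S(=O)(C/C=C(\C)CC/C=C(\C)CCC=C(C)C)c1ccccc1 | intermediate
4 | prenyl acetate, 3-methylbut-2-en-1-yl acetate | CC(=O)OCC=C(C)C | starting material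
5 | (2E)-4-hydroxy-3-methylbut-2-en-1-yl acetate | CC(=O)OC/C=C(\C)CO | intermediate
6 | (2E)-4-bromo-3-methylbut-2-en-1-yl acetate | CC(=O)OC/C=C(\C)CBr | intermediate
7 | lithiated (2E,6E)-farnesyl phenyl sulfone (C1 carbanion, lithium salt) | [Li+].O=S(=O)([CH-]/C=C(\C)CC/C=C(\C)CCC=C(C)C)c1ccccc1 | intermediate (not isolated)
8 | (2E,6E,10E)-3,7,11,15-tetramethyl-5-(phenylsulfonyl)hexadeca-2,6,10,14-tetraen-1-yl acetate, racemic at C5 | CC(=O)OC/C=C(\C)CC(/C=C(\C)CC/C=C(\C)CCC=C(C)C)S(=O)(=O)c1ccccc1 | intermediate
9 | (2E,6E)-3,7-dimethyl-5-(phenylsulfonyl)-9-[(1S)-2,6,6-trimethylcyclohex-2-en-1-yl]nona-2,6-dien-1-yl acetate, both C5 epimers | CC(=O)OC/C=C(\C)CC(/C=C(\C)CC[C@@H]1C(C)=CCCC1(C)C)S(=O)(=O)c1ccccc1 | intermediate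
10 | lithium (2E,6E)-3,7-dimethyl-5-(phenylsulfonyl)-9-[(1S)-2,6,6-trimethylcyclohex-2-en-1-yl]nona-2,6-dien-1-olate, both C5 epimers | [Li+].[O-]C/C=C(\C)CC(/C=C(\C)CC[C@@H]1C(C)=CCCC1(C)C)S(=O)(=O)c1ccccc1 | intermediate (not isolated)
11 | (2E,6E)-3,7-dimethyl-9-[(1S)-2,6,6-trimethylcyclohex-2-en-1-yl]nona-2,6-dien-1-ol | OC/C=C(\C)CC/C=C(\C)CC[C@@H]1C(C)=CCCC1(C)C | intermediate
12 | oleic acid, (9Z)-octadec-9-enoic acid | CCCCCCCC/C=C\CCCCCCCC(=O)O | starting material
13 | (2E,6E)-3,7-dimethyl-9-[(1S)-2,6,6-trimethylcyclohex-2-en-1-yl]nona-2,6-dien-1-yl (9Z)-octadec-9-enoate | CCCCCCCC/C=C\CCCCCCCC(=O)OC/C=C(\C)CC/C=C(\C)CC[C@@H]1C(C)=CCCC1(C)C | target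

**Totals**
Total step count: 7. Longest linear sequence: 6 steps (4 → 5 → 6 → 8 → 9 → 11 → 13; the farnesol branch joins after one step).

**Steps most likely to fail**

Step 5 (cyclisation). The risks are slow protonation because the acetate and sulfone bind the acid, partial onward cyclisation, a lower ee than with the known substrates, and exocyclic or tetrasubstituted olefin isomers (these would be removed on AgNO3-impregnated silica). The fallback forms the ring on the C15 fragment before the fragments are joined. It sets out from 3, which is treated with the same chiral acid in toluene at −78 °C to give {[(2E)-3-methyl-5-[(1S)-2,6,6-trimethylcyclohex-2-en-1-yl]pent-2-en-1-yl]sulfonyl}benzene F1. This substrate has no allylic acetate and no remote stereocentre, and its product is a single compound whose olefin isomers can be removed and whose ee can be raised by recrystallisation or chiral chromatography. F1 is deprotonated with n-BuLi in THF at −78 °C to its lithio derivative F2, which is alkylated with bromide 6; the fallback comes back to the route at 9.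

Step 6 (desulfonylation). The risks are allylic transposition or E/Z loss at C6=C7 and ionisation of the C1 allylic oxygen by palladium. The fallback replaces the palladium hydride chemistry by a dissolving-metal C–S cleavage on the free alcohol. It sets out from 9, which is deacetylated with K2CO3 in MeOH to (2E,6E)-3,7-dimethyl-5-(phenylsulfonyl)-9-[(1S)-2,6,6-trimethylcyclohex-2-en-1-yl]nona-2,6-dien-1-ol F3. F3 is then reduced with Li in EtNH2/THF at −78 °C, and the fallback comes back to the route at 11.

Step 4 (coupling). The risk is attack of the carbanion on the acetate, or its enolisation, instead of SN2 alkylation. The fallback uses an ester-free electrophile and restores the acetate afterwards. It sets out from 6, which is reduced with i-Bu2AlH in CH2Cl2 at −78 °C to (2E)-4-bromo-3-methylbut-2-en-1-ol F4. F4 is protected with dihydropyran and pyridinium p-toluenesulfonate as 2-{[(2E)-4-bromo-3-methylbut-2-en-1-yl]oxy}oxane F5. Carbanion 7 is alkylated with F5 to give 2-{[(2E,6E,10E)-3,7,11,15-tetramethyl-5-(phenylsulfonyl)hexadeca-2,6,10,14-tetraen-1-yl]oxy}oxane F6. Methanolysis with pyridinium p-toluenesulfonate gives (2E,6E,10E)-3,7,11,15-tetramethyl-5-(phenylsulfonyl)hexadeca-2,6,10,14-tetraen-1-ol F7, and acetylation with Ac2O/pyridine comes back to the route at 8.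

**Further compounds**
F1 | step 5 | {[(2E)-3-methyl-5-[(1S)-2,6,6-trimethylcyclohex-2-en-1-yl]pent-2-en-1-yl]sulfonyl}benzene | O=S(=O)(C/C=C(\C)CC[C@@H]1C(C)=CCCC1(C)C)c1ccccc1
F2 | step 5 | lithio derivative of F1 (C1 carbanion, lithium salt) | [Li+].O=S(=O)([CH-]/C=C(\C)CC[C@@H]1C(C)=CCCC1(C)C)c1ccccc1
F3 | step 6 | (2E,6E)-3,7-dimethyl-5-(phenylsulfonyl)-9-[(1S)-2,6,6-trimethylcyclohex-2-en-1-yl]nona-2,6-dien-1-ol, both C5 epimers | OC/C=C(\C)CC(/C=C(\C)CC[C@@H]1C(C)=CCCC1(C)C)S(=O)(=O)c1ccccc1
F4 | step 4 | (2E)-4-bromo-3-methylbut-2-en-1-ol | OC/C=C(\C)CBr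
F5 | step 4 | 2-{[(2E)-4-bromo-3-methylbut-2-en-1-yl]oxy}oxane | C1CCCC(OC/C=C(\C)CBr)O1
F6 | step 4 | 2-{[(2E,6E,10E)-3,7,11,15-tetramethyl-5-(phenylsulfonyl)hexadeca-2,6,10,14-tetraen-1-yl]oxy}oxane | C1CCCC(OC/C=C(\C)CC(/C=C(\C)CC/C=C(\C)CCC=C(C)C)S(=O)(=O)c2ccccc2)O1
F7 | step 4 | (2E,6E,10E)-3,7,11,15-tetramethyl-5-(phenylsulfonyl)hexadeca-2,6,10,14-tetraen-1-ol | OC/C=C(\C)CC(/C=C(\C)CC/C=C(\C)CCC=C(C)C)S(=O)(=O)c1ccccc1
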